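**Retrosynthetic overview**
1. Last C–C bond: ring carbon to triene, by Suzuki–Miyaura coupling of a bromohydroquinone with a trienyl boronate that already carries the aminocyclopentenone amide; the hydroquinone is then oxidised to the quinone.
2. The bromohydroquinone comes from the chloro-amido-p-quinone by 1,4-addition of HBr; the quinone comes from 2-chlorophenol (nitration, reduction, N-acylation, Teuber oxidation).
3. Key disconnection: C6–C7 of the acyl chain (butyl to the stereocentre). It is made on the intact dienoate by a nickel-catalysed enantioconvergent radical cross-coupling of a racemic dienyl bromide with n-BuZnBr, which sets 6R directly; the bromide itself comes from a radical Wohl–Ziegler bromination.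
4. Trienyl boronate: vinylogous Horner–Wadsworth–Emmons reaction of 3-boronoacrolein pinacol ester, saponification, amide coupling.
5. Rings: none is built. The six-membered ring is that of 2-chlorophenol (phenol → quinone → hydroquinone → quinone); the five-membered ring is bought.

Assumption 1: 2-amino-3-hydroxycyclopent-2-en-1-one is taken as commercial (sold as its hydrochloride); it is drawn and counted as the free base and the salt is neutralised in the flask.
Assumption 2: 3-boronoacrolein is bought as its pinacol ester; the pinacol is treated as a protecting group on boron, lost in the coupling, and not counted as part of the starting material.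

**Route**

Step 1
Reactants: 1 (E)-2-methylpent-2-enal
Product: 2 ethyl (2E,4E)-2,4-dimethylhepta-2,4-dienoate
Conditions: Ph3P=C(CH3)CO2Et (1.2 equiv), PhMe, 90 °C
Reagents that add atoms: ethyl 2-(triphenylphosphoranylidene)propanoate, CCOC(=O)C(C)=P(c1ccccc1)(c1ccccc1)c1ccccc1
Why: Wittig olefination with an α-methyl stabilised ylide gives the trisubstituted E-enoate with high selectivity and leaves the E geometry of the enal untouched.

Step 2
Reactants: 2 ethyl (2E,4E)-2,4-dimethylhepta-2,4-dienoate
Product: 3 ethyl (2E,4E)-6-bromo-2,4-dimethylhepta-2,4-dienoate (racemic at C6)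
Conditions: NBS (1.05 equiv), AIBN (5 mol%), PhCF3, 80 °C
Reagents that add atoms: N-bromosuccinimide, O=C1CCC(=O)N1Br
Why: Wohl–Ziegler radical bromination; hydrogen abstraction is fastest at the secondary C6–H because it gives the pentadienyl radical conjugated through to the ester, and bromine transfer at C6 gives the fully conjugated bromide (the parallel of the ε-bromination of sorbate esters); C6 is deliberately racemic here.

Step 3
Reactants: 3 ethyl (2E,4E)-6-bromo-2,4-dimethylhepta-2,4-dienoate; 4 n-butylzinc bromide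
Product: 5 ethyl (2E,4E,6R)-2,4,6-trimethyldeca-2,4-dienoate
Conditions: 4 (1.6 equiv, 0.5 M in THF), NiCl2·DME (5 mol%), 2,6-bis[(4S)-4-(2-phenylethyl)-4,5-dihydrooxazol-2-yl]pyridine (5.5 mol%), NaCl (4 equiv), DMA/DMF 1:1, −10 °C
Reagents that add atoms: none
Why: Proposed new method: the nickel/pybox enantioconvergent Negishi coupling of racemic secondary allylic chlorides with alkylzinc halides (closest known reaction type, including γ-selective coupling of ester-conjugated allyl chlorides) is extended to a dienyl bromide; monovalent nickel abstracts the halogen to give a planar pentadienyl radical, so both enantiomers and any regioisomeric bromide converge, the radical is captured by the chiral divalent nickel–butyl complex, and C–C reductive elimination occurs at the least hindered, methyl-bearing terminus C6 (bond formation at C2 or C4 would create quaternary carbons and break conjugation), where the pybox ligand selects the face and sets 6R.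

Step 4
Reactants: 5 ethyl (2E,4E,6R)-2,4,6-trimethyldeca-2,4-dienoate
Product: 6 (2E,4E,6R)-2,4,6-trimethyldeca-2,4-dienoic acid
Conditions: LiOH (5 equiv), THF/MeOH/H2O 3:1:1, 40 °C; then 1 M HCl
Reagents that add atoms: lithium hydroxide (hydroxide oxygen), [Li+].[OH-]
Why: Ester saponification; the remote C6 stereocentre and the diene geometry are not affected by aqueous hydroxide.

Step 5
Reactants: 7 2-chlorophenol
Product: 8 2-chloro-6-nitrophenol
Conditions: HNO3 (65%, 1.05 equiv), AcOH, 5–10 °C; steam distillation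
Reagents that add atoms: nitric acid, O[N+](=O)[O-]
Why: Electrophilic aromatic nitration directed ortho/para by the hydroxyl group; the intramolecularly hydrogen-bonded ortho isomer is steam-volatile and is separated from the 4-nitro isomer (the ortho isomer is the minor product; acceptable on cheap material in the first step).

Step 6
Reactants: 8 2-chloro-6-nitrophenol
Product: 9 2-amino-6-chlorophenol
Conditions: H2 (1 atm), 5% Pt/C (sulfided), EtOAc, rt
Reagents that add atoms: none
Why: Chemoselective catalytic hydrogenation of the nitro group; the sulfided platinum catalyst suppresses C–Cl hydrogenolysis.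

Step 7
Reactants: 6 (2E,4E,6R)-2,4,6-trimethyldeca-2,4-dienoic acid; 9 2-amino-6-chlorophenol
Product: 11 (2E,4E,6R)-N-(3-chloro-2-hydroxyphenyl)-2,4,6-trimethyldeca-2,4-dienamide, via (2E,4E,6R)-2,4,6-trimethyldeca-2,4-dienoyl chloride 10 (not isolated)
Conditions: (COCl)2, DMF (cat.), CH2Cl2, 0 °C to rt, evaporate; then 9, pyridine, CH2Cl2, 0 °C
Reagents that add atoms: oxalyl chloride, O=C(Cl)C(=O)Cl (supplies the chlorine of 10; none of its atoms stays in 11)
Why: N-acylation of the aniline by the acid chloride; the amine is far more nucleophilic than the hydrogen-bonded phenol, and any O-acyl by-product is cleaved by a K2CO3/MeOH wash.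

Step 8
Reactants: 11 (2E,4E,6R)-N-(3-chloro-2-hydroxyphenyl)-2,4,6-trimethyldeca-2,4-dienamide
Product: 12 (2E,4E,6R)-N-(5-chloro-3,6-dioxocyclohexa-1,4-dien-1-yl)-2,4,6-trimethyldeca-2,4-dienamide
Conditions: (KSO3)2NO (Fremy's salt, 2.5 equiv), KH2PO4 (aq), acetone/H2O, rt
Reagents that add atoms: potassium nitrosodisulfonate, [K+].[K+].[O-]S(=O)(=O)N([O])S(=O)(=O)[O-]
Why: Teuber oxidation; the nitroxyl radical abstracts the phenolic hydrogen and a second equivalent delivers oxygen to the free para position to give the p-quinone, while the dienamide is inert to this mild oxidant.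

Step 9
Reactants: 12 (2E,4E,6R)-N-(5-chloro-3,6-dioxocyclohexa-1,4-dien-1-yl)-2,4,6-trimethyldeca-2,4-dienamide
Product: 13 (2E,4E,6R)-N-(4-bromo-3-chloro-2,5-dihydroxyphenyl)-2,4,6-trimethyldeca-2,4-dienamide
Conditions: HBr (33% in AcOH, 1.1 equiv), CH2Cl2, −20 to 0 °C
Reagents that add atoms: hydrogen bromide, Br
Why: Acid-promoted 1,4-addition of bromide to the quinone followed by enolisation (hydrohalogenation of a quinone); the ring CH next to the chlorine is the only electrophilic CH because the CH next to nitrogen is the electron-rich carbon of a vinylogous amide, and the bromohydroquinone is not re-oxidised by 12 since a halogenated quinone is the stronger oxidant.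

Step 10
Reactants: 14 (E)-3-(4,4,5,5-tetramethyl-1,3,2-dioxaborolan-2-yl)prop-2-enal
Product: 15 ethyl (2E,4E,6E)-7-(4,4,5,5-tetramethyl-1,3,2-dioxaborolan-2-yl)hepta-2,4,6-trienoate
Conditions: (EtO)2P(O)CH2CH=CHCO2Et, LiN(SiMe3)2, THF, −78 to 0 °C
Reagents that add atoms: triethyl 4-phosphonocrotonate, CCOC(=O)/C=C/CP(=O)(OCC)OCC
Why: Vinylogous Horner–Wadsworth–Emmons olefination gives the new E double bond (minor 4Z isomer removed or isomerised with catalytic iodine) and the alkenyl pinacol boronate tolerates the lithiated phosphonate at low temperature.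

Step 11
Reactants: 15 ethyl (2E,4E,6E)-7-(4,4,5,5-tetramethyl-1,3,2-dioxaborolan-2-yl)hepta-2,4,6-trienoate
Product: 16 (2E,4E,6E)-7-(4,4,5,5-tetramethyl-1,3,2-dioxaborolan-2-yl)hepta-2,4,6-trienoic acid
Conditions: LiOH (2 equiv), THF/H2O, 0 °C to rt; then HCl to pH 4
Reagents that add atoms: lithium hydroxide (hydroxide oxygen), [Li+].[OH-]
Why: Ester saponification; the pinacol boronate forms a reversible hydroxy-ate complex and is recovered on acidification.

Step 12
Reactants: 16 (2E,4E,6E)-7-(4,4,5,5-tetramethyl-1,3,2-dioxaborolan-2-yl)hepta-2,4,6-trienoic acid; 17 2-amino-3-hydroxycyclopent-2-en-1-one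
Product: 18 (2E,4E,6E)-N-(2-hydroxy-5-oxocyclopent-1-en-1-yl)-7-(4,4,5,5-tetramethyl-1,3,2-dioxaborolan-2-yl)hepta-2,4,6-trienamide
Conditions: EDC·HCl, HOAt, Et3N, DMF, 0 °C to rt
Reagents that add atoms: none
Why: Carbodiimide amide coupling; any O-acyl enol ester formed first rearranges by O-to-N acyl shift to the amide of the vinylogous amide nitrogen.

Step 13
Reactants: 13 (2E,4E,6R)-N-(4-bromo-3-chloro-2,5-dihydroxyphenyl)-2,4,6-trimethyldeca-2,4-dienamide; 18 (2E,4E,6E)-N-(2-hydroxy-5-oxocyclopent-1-en-1-yl)-7-(4,4,5,5-tetramethyl-1,3,2-dioxaborolan-2-yl)hepta-2,4,6-trienamide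
Product: 20 chinikomycin B, via hydroquinone form of chinikomycin B 19 (not isolated)
Conditions: PdCl2(dppf) (8 mol%), K3PO4 (aq, degassed), THF, 50 °C, argon; then pH 5 buffer, EtOAc extract, Ag2O, Na2SO4, rt
Reagents that add atoms: none
Why: Suzuki–Miyaura coupling; zerovalent palladium inserts into the aryl C–Br bond in preference to C–Cl and the alkenyl boronate transfers with retention of the E geometry, after which Ag2O oxidises the electron-rich hydroquinone to the quinone without touching the polyenes.

**Compound list**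
1 | (E)-2-methylpent-2-enal | CC/C=C(\C)C=O | starting material
2 | ethyl (2E,4E)-2,4-dimethylhepta-2,4-dienoate | CC/C=C(\C)/C=C(\C)C(=O)OCC | intermediate
3 | ethyl (2E,4E)-6-bromo-2,4-dimethylhepta-2,4-dienoate (racemic) | CC(Br)/C=C(\C)/C=C(\C)C(=O)OCC | intermediate
4 | n-butylzinc bromide | CCCC[Zn]Br | starting material
5 | ethyl (2E,4E,6R)-2,4,6-trimethyldeca-2,4-dienoate | CCCC[C@@H](C)/C=C(C)/C=C(\C)C(=O)OCC | intermediate
6 | (2E,4E,6R)-2,4,6-trimethyldeca-2,4-dienoic acid | CCCC[C@@H](C)/C=C(C)/C=C(\C)C(=O)O | intermediate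
7 | 2-chlorophenol | Oc1ccccc1Cl | starting material
8 | 2-chloro-6-nitrophenol | Oc1c(Cl)cccc1[N+](=O)[O-] | intermediate
9 | 2-amino-6-chlorophenol | Nc1cccc(Cl)c1O | intermediate
10 | (2E,4E,6R)-2,4,6-trimethyldeca-2,4-dienoyl chloride | CCCC[C@@H](C)/C=C(C)/C=C(\C)C(=O)Cl | intermediate (not isolated)
11 | (2E,4E,6R)-N-(3-chloro-2-hydroxyphenyl)-2,4,6-trimethyldeca-2,4-dienamide | CCCC[C@@H](C)/C=C(C)/C=C(\C)C(=O)Nc1cccc(Cl)c1O | intermediate
12 | (2E,4E,6R)-N-(5-chloro-3,6-dioxocyclohexa-1,4-dien-1-yl)-2,4,6-trimethyldeca-2,4-dienamide | CCCC[C@@H](C)/C=C(C)/C=C(\C)C(=O)NC1=CC(=O)C=C(Cl)C1=O | intermediate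
13 | (2E,4E,6R)-N-(4-bromo-3-chloro-2,5-dihydroxyphenyl)-2,4,6-trimethyldeca-2,4-dienamide | CCCC[C@@H](C)/C=C(C)/C=C(\C)C(=O)Nc1cc(O)c(Br)c(Cl)c1O | intermediate
14 | (E)-3-(4,4,5,5-tetramethyl-1,3,2-dioxaborolan-2-yl)prop-2-enal (3-boronoacrolein pinacol ester) | O=C/C=C/B1OC(C)(C)C(C)(C)O1 | starting material
15 | ethyl (2E,4E,6E)-7-(4,4,5,5-tetramethyl-1,3,2-dioxaborolan-2-yl)hepta-2,4,6-trienoate | CCOC(=O)/C=C/C=C/C=C/B1OC(C)(C)C(C)(C)O1 | intermediate
16 | (2E,4E,6E)-7-(4,4,5,5-tetramethyl-1,3,2-dioxaborolan-2-yl)hepta-2,4,6-trienoic acid | OC(=O)/C=C/C=C/C=C/B1OC(C)(C)C(C)(C)O1 | intermediate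
17 | 2-amino-3-hydroxycyclopent-2-en-1-one | NC1=C(O)CCC1=O | starting material
18 | (2E,4E,6E)-N-(2-hydroxy-5-oxocyclopent-1-en-1-yl)-7-(4,4,5,5-tetramethyl-1,3,2-dioxaborolan-2-yl)hepta-2,4,6-trienamide | O=C(/C=C/C=C/C=C/B1OC(C)(C)C(C)(C)O1)NC1=C(O)CCC1=O | intermediate
19 | hydroquinone form of chinikomycin B: (2E,4E,6R)-N-[3-chloro-2,5-dihydroxy-4-[(1E,3E,5E)-7-[(2-hydroxy-5-oxocyclopent-1-en-1-yl)amino]-7-oxohepta-1,3,5-trien-1-yl]phenyl]-2,4,6-trimethyldeca-2,4-dienamide | CCCC[C@@H](C)/C=C(C)/C=C(\C)C(=O)Nc1cc(O)c(/C=C/C=C/C=C/C(=O)NC2=C(O)CCC2=O)c(Cl)c1O | intermediate (not isolated)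
20 | chinikomycin B | CCCC[C@@H](C)/C=C(C)/C=C(\C)C(=O)NC1=CC(=O)C(/C=C/C=C/C=C/C(=O)NC2=C(O)CCC2=O)=C(Cl)C1=O | target

**Step count**
Total: 13 steps. Longest linear sequence: 8 steps (1, 2, 3, 4, 7, 8, 9, 13).

**Steps most likely to fail, with fallbacks**

Step 3 (dienyl enantioconvergent coupling). The risks are bond formation at C4 or C2, lower enantioselectivity than with simple 1,3-disubstituted allyl systems, and partial 4E/4Z scrambling through the pentadienyl intermediate. The sense of induction of the (S,S)-ligand on this substrate has to be checked on the first run (rotation or chiral GC of 5); the (R,R)-ligand is used if the 6S ester is found. Fallback, setting out from 4 and returning at 5: the stereocentre is made on a symmetric allyl system of the precedented class and both trisubstituted olefins are built afterwards by polar chemistry. Commercial racemic (E)-pent-3-en-2-ol F1 is converted with SOCl2 into racemic (E)-4-chloropent-2-ene F2. This is coupled with 4 under the catalyst of step 3 to give (R,E)-4-methyloct-2-ene F3. Ozonolysis (O3, CH2Cl2, −78 °C, then Me2S) gives (R)-2-methylhexanal F4. Wittig reaction with Ph3P=C(CH3)CHO gives (R,E)-2,4-dimethyloct-2-enal F5, and a second Wittig reaction with the ylide of step 1 gives 5.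

Step 13 (Suzuki coupling on the free bromohydroquinone). The risks are slow oxidative addition into the electron-rich, doubly ortho-substituted phenoxide bromide and air sensitivity of the hydroquinone under base. Fallback, setting out from 13 and returning at 19: the phenols are masked, so the coupling is run on a neutral aryl bromide. Compound 13 is converted with MOMCl and i-Pr2NEt into (2E,4E,6R)-N-[4-bromo-3-chloro-2,5-bis(methoxymethoxy)phenyl]-2,4,6-trimethyldeca-2,4-dienamide F6. Coupling with 18 under the same palladium conditions gives the bis(methoxymethyl) ether of 19 F7. The acetals are removed with HCl in MeOH at 0 °C to give 19, which Ag2O oxidises to 20 as in step 13.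

Step 2 (Wohl–Ziegler bromination). The risks are competing bromination of the C2 and C4 methyl groups, over-bromination, and loss of HBr to a triene. Fallback, setting out from 1 and returning at 5: the allylic halide is made by polar vinylogous halogenation before the diene is assembled. Compound 1 is converted (Me3SiCl, Et3N, NaI, MeCN) into (3E)-2-methyl-1-(trimethylsilyloxy)penta-1,3-diene F8. γ-Chlorination with N-chlorosuccinimide gives racemic (E)-4-chloro-2-methylpent-2-enal F9. Wittig reaction with the ylide of step 1 gives racemic ethyl (2E,4E)-6-chloro-2,4-dimethylhepta-2,4-dienoate F10, which takes the place of 3 in step 3 and gives 5.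

**Further compounds**
F1 | step 3 | (E)-pent-3-en-2-ol (racemic) | C/C=C/C(C)O
F2 | step 3 | (E)-4-chloropent-2-ene (racemic) | C/C=C/C(C)Cl
F3 | step 3 | (R,E)-4-methyloct-2-ene | CCCC[C@@H](C)/C=C/C
F4 | step 3 | (R)-2-methylhexanal | CCCC[C@@H](C)C=O
F5 | step 3 | (R,E)-2,4-dimethyloct-2-enal | CCCC[C@@H](C)/C=C(\C)C=O
F6 | step 13 | (2E,4E,6R)-N-[4-bromo-3-chloro-2,5-bis(methoxymethoxy)phenyl]-2,4,6-trimethyldeca-2,4-dienamide | CCCC[C@@H](C)/C=C(C)/C=C(\C)C(=O)Nc1cc(OCOC)c(Br)c(Cl)c1OCOC
F7 | step 13 | bis(methoxymethyl) ether of 19 | CCCC[C@@H](C)/C=C(C)/C=C(\C)C(=O)Nc1cc(OCOC)c(/C=C/C=C/C=C/C(=O)NC2=C(O)CCC2=O)c(Cl)c1OCOC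
F8 | step 2 | (3E)-2-methyl-1-(trimethylsilyloxy)penta-1,3-diene | C/C=C/C(C)=CO[Si](C)(C)C
F9 | step 2 | (E)-4-chloro-2-methylpent-2-enal (racemic) | CC(Cl)/C=C(\C)C=O
F10 | step 2 | ethyl (2E,4E)-6-chloro-2,4-dimethylhepta-2,4-dienoate (racemic) | CC(Cl)/C=C(\C)/C=C(\C)C(=O)OCC
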